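Target ⇐ acylation of the 3β-alcohol ⇐ Luche reduction of the 4-en-3-one ⇐ C3–H oxidation of methyl 8β-acetoxyeudesma-4,11(13)-dien-12-oate.
The plan rests on the C5–C10 bond shared by rings A and B, with C15 on C4 and C14 on C10: this is the pattern left when the C4=C5 and C1=C10 alkenes of a ten-membered (E,E)-germacra-1(10),4-diene bond across the ring, so the eudesmadiene is cut at C5–C10 to methyl 8β-acetoxygermacra-1(10)E,4E,11(13)-trien-12-oate.
Germacratriene ⇐ C7–C8 bond: chromium-catalysed asymmetric intramolecular allylation of a linear ω-formyl (Z)-2-(bromomethyl)enoate, which sets C7 and C8 and closes the ten-membered ring.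
Linear chain ⇐ two zirconium-catalysed carboaluminations (C10=C1 and C4=C5, both E), a Negishi coupling (C1–C2), ethylene oxide (C6, C7) and a vinylalumination with methyl propiolate (C11–C13).
Ring order: ten-membered carbocycle first (step 10), then rings A and B together in one bond-forming event (step 12); the C3 oxygen comes last.

Key step: step 12

Remark (assumption): L* in step 10 is (S,S)-3,6-diphenyl-1,8-bis(4-isopropyl-4,5-dihydrooxazol-2-yl)-9H-carbazole, taken to deliver the (7R,8R) ring (the (R,R) antipode is used if a trial closure shows the opposite sense); the ten-membered-ring compounds of steps 10 to 12 cyclise on acidic silica and undergo Cope rearrangement on heating, so they are kept below 30 °C and purified on Et3N-deactivated silica.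

Step 1
Reactants: 1 tert-butyl(but-3-yn-1-yloxy)dimethylsilane
Product: 3 (E)-tert-butyl[(4-iodo-3-methylbut-3-en-1-yl)oxy]dimethylsilane, via alkenyldimethylalane 2 (not isolated)
Conditions: Me3Al, Cp2ZrCl2 (25 mol %), CH2Cl2, 0 °C → rt; then I2, THF, −30 → 0 °C
Reagents that add atoms: trimethylaluminium, C[Al](C)C; iodine, II
Why: Negishi zirconium-catalysed carboalumination adds the methyl group and aluminium syn across the terminal alkyne with methyl on the internal carbon, and iodinolysis of the C–Al bond with retention fixes the (E)-C10=C1 alkene of the later ring (germacrane numbering) as an alkenyl iodide.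

Step 2
Reactants: 3 (E)-tert-butyl[(4-iodo-3-methylbut-3-en-1-yl)oxy]dimethylsilane; 4 (4-bromobut-1-yn-1-yl)trimethylsilane
Product: 6 (E)-tert-butyldimethyl{[3-methyl-8-(trimethylsilyl)oct-3-en-7-yn-1-yl]oxy}silane, via alkylzinc bromide 5 (not isolated)
Conditions: 4, activated Zn dust, LiCl, THF, 50 °C; then 3, Pd(PPh3)4 (5 mol %, zerovalent palladium), THF, rt → 40 °C
Reagents that add atoms: none
Why: Negishi cross-coupling of a primary alkylzinc with an alkenyl iodide forms the sp3–sp2 bond C1–C2 with retention of the (E) geometry, and the silyl cap keeps the acidic alkyne C–H away from the organozinc.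

Step 3
Reactants: 6 (E)-tert-butyldimethyl{[3-methyl-8-(trimethylsilyl)oct-3-en-7-yn-1-yl]oxy}silane
Product: 7 (E)-tert-butyldimethyl[(3-methyloct-3-en-7-yn-1-yl)oxy]silane
Conditions: K2CO3 (0.3 equiv), MeOH, rt
Reagents that add atoms: none
Why: Methoxide-mediated protodesilylation cleaves only the alkynyl C–Si bond, the silyl ether and the alkene being inert.

Step 4
Reactants: 7 (E)-tert-butyldimethyl[(3-methyloct-3-en-7-yn-1-yl)oxy]silane; 8 ethylene oxide
Product: 11 (3E,7E)-10-(tert-butyldimethylsilyloxy)-4,8-dimethyldeca-3,7-dien-1-ol, via dienyldimethylalane 9 (not isolated), via lithium alanate 10 (not isolated)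
Conditions: Me3Al, Cp2ZrCl2 (25 mol %), CH2Cl2, rt; excess Me3Al removed in vacuo; n-BuLi, hexane, 0 °C; ethylene oxide, THF, 0 °C → rt; aqueous work-up
Reagents that add atoms: trimethylaluminium, C[Al](C)C
Why: A second Negishi carboalumination sets the (E)-C4=C5 alkene by syn addition, and the alkenylalanate formed with n-BuLi opens ethylene oxide with retention at the alkenyl carbon, adding C6 and C7 as a homoallylic alcohol.

Step 5
Reactants: 11 (3E,7E)-10-(tert-butyldimethylsilyloxy)-4,8-dimethyldeca-3,7-dien-1-ol
Product: 12 (3E,7E)-10-(tert-butyldimethylsilyloxy)-4,8-dimethyldeca-3,7-dienal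
Conditions: Dess–Martin periodinane, pyridine, CH2Cl2, 0 °C → rt; used crude
Reagents that add atoms: none
Why: Dess–Martin oxidation under pyridine buffering should give the β,γ-unsaturated aldehyde without shifting the C4=C5 alkene into conjugation.

Step 6
Reactants: 12 (3E,7E)-10-(tert-butyldimethylsilyloxy)-4,8-dimethyldeca-3,7-dienal; 13 methyl propiolate
Product: 15 methyl (5E,9E)-12-(tert-butyldimethylsilyloxy)-3-hydroxy-6,10-dimethyl-2-methylidenedodeca-5,9-dienoate (racemic at C3), via α-aluminoacrylate 14 (not isolated)
Conditions: i-Bu2AlH, N-methylmorpholine N-oxide, THF, 0 °C; 13, 0 °C; then 12, 0 °C → rt; Rochelle-salt work-up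
Reagents that add atoms: none
Why: Vinylalumination, in which hydroalumination of the propiolate gives the α-aluminoacrylate that adds to the aldehyde, delivers the Morita–Baylis–Hillman-type alcohol under non-basic conditions that do not isomerise the β,γ-unsaturated aldehyde; the carbinol centre is racemic and is erased in step 7.

Step 7
Reactants: 15 methyl (5E,9E)-12-(tert-butyldimethylsilyloxy)-3-hydroxy-6,10-dimethyl-2-methylidenedodeca-5,9-dienoate
Product: 16 methyl (2Z,5E,9E)-2-(bromomethyl)-12-(tert-butyldimethylsilyloxy)-6,10-dimethyldodeca-2,5,9-trienoate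
Conditions: NBS, Me2S, CH2Cl2, 0 °C → rt
Reagents that add atoms: N-bromosuccinimide, O=C1CCC(=O)N1Br
Why: Bromination of the Baylis–Hillman alcohol with the NBS–Me2S sulfonium reagent (Corey–Kim type) proceeds with allylic transposition (SN2′) to the thermodynamically preferred (Z)-2-(bromomethyl)enoate, the geometry that later dictates the 7,8-cis relationship, while the isolated alkenes and the silyl ether are not touched.

Step 8
Reactants: 16 methyl (2Z,5E,9E)-2-(bromomethyl)-12-(tert-butyldimethylsilyloxy)-6,10-dimethyldodeca-2,5,9-trienoate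
Product: 17 methyl (2Z,5E,9E)-2-(bromomethyl)-12-hydroxy-6,10-dimethyldodeca-2,5,9-trienoate
Conditions: HF·pyridine, pyridine, THF, 0 °C → rt
Reagents that add atoms: none
Why: Buffered HF·pyridine cleaves the primary silyl ether by Si–F bond formation while the allylic bromide, which would not survive basic fluoride, stays intact.

Step 9
Reactants: 17 methyl (2Z,5E,9E)-2-(bromomethyl)-12-hydroxy-6,10-dimethyldodeca-2,5,9-trienoate
Product: 18 methyl (2Z,5E,9E)-2-(bromomethyl)-6,10-dimethyl-12-oxododeca-2,5,9-trienoate
Conditions: Dess–Martin periodinane, pyridine, CH2Cl2, 0 °C; used at once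
Reagents that add atoms: none
Why: Neutral Dess–Martin oxidation tolerates the allylic bromide and delivers the second β,γ-unsaturated aldehyde (C8) for immediate ring closure.

Step 10
Reactants: 18 methyl (2Z,5E,9E)-2-(bromomethyl)-6,10-dimethyl-12-oxododeca-2,5,9-trienoate
Product: 20 methyl (7R,8R)-8β-hydroxygermacra-1(10)E,4E,11(13)-trien-12-oate, via trimethylsilyl ether 19 (not isolated)
Conditions: CrCl2 (10 mol %), L* (12 mol %), Mn powder, Me3SiCl, i-Pr2NEt (0.3 equiv), THF, syringe-pump addition of 18 to 5 mM, rt; then Bu4NF, AcOH, THF, 0 °C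
Reagents that add atoms: none
Why: This is a catalytic asymmetric Nozaki–Hiyama–Kishi allylation run intramolecularly: divalent chromium turns the allylic bromide into a 2-(chromiomethyl)enoate that adds through its γ-carbon C7 to the C8 aldehyde in a closed six-membered chair (Zimmerman–Traxler) transition state, the (Z)-alkene placing the C6 chain axial so that C7 and C8 should emerge syn (7,8-cis), while the chiral tridentate ligand on trivalent chromium selects the aldehyde face and hence the absolute (7R,8R) configuration; Me3SiCl releases the product as silyl ether 19, Mn returns chromium to the divalent state, and high dilution favours the ten-membered ring over oligomers.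

Step 11
Reactants: 20 methyl (7R,8R)-8β-hydroxygermacra-1(10)E,4E,11(13)-trien-12-oate
Product: 21 methyl (7R,8R)-8β-acetoxygermacra-1(10)E,4E,11(13)-trien-12-oate
Conditions: Ac2O, DMAP, pyridine, CH2Cl2, 0 °C → rt
Reagents that add atoms: acetic anhydride, CC(=O)OC(C)=O
Why: DMAP-catalysed acetylation caps O8 without touching a stereocentre and blocks acid-catalysed lactonisation onto the C12 ester in step 12.

Step 12
Reactants: 21 methyl (7R,8R)-8β-acetoxygermacra-1(10)E,4E,11(13)-trien-12-oate
Product: 24 methyl (7R,8R,10R)-8β-acetoxyeudesma-4,11(13)-dien-12-oate, via 3-ene isomer 22 (not isolated), via 4(15)-ene isomer 23 (not isolated)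
Conditions: TsOH·H2O (0.3 equiv), CH2Cl2, 0 °C → rt, then 40 °C until the alkene isomers converge
Reagents that add atoms: none
Why: TsOH protonates C1 of the C1=C10 alkene and, in the crossed chair–chair conformer of the ten-membered ring, C5 of the C4=C5 alkene bonds to the emerging tertiary C10 cation; the tertiary C4 cation then loses H3, H15 or H5 to give 22, 23 and 24, and re-protonation of 22 and 23 by the same acid funnels them to the tetrasubstituted alkene 24. The closest known reaction is the acid-induced transannular cation–olefin cyclisation of germacra-1(10),4-dienes and germacranolides to eudesmanes. One bond, C5–C10, closes both rings: ring A in a 6-endo mode (C4=C5 and C1=C10 both lie inside the new ring) and ring B in the complementary 6-exo mode (C4 and C1 stay outside it). C10 is the only new stereocentre, and its methyl group should end β (10R), cis to the C7 arm, because bonding occurs in the conformer that holds the branched C7 substituent pseudo-equatorial with C14 and C15 on the same face, the smaller 8β-acetoxy group taking the pseudo-axial site; C7 and C8 are not touched. The step needs conformer selection for C10, initiation at C1 and not at the acrylate, and final loss of H5: the first rests on the larger conformational demand of the sp2-branched C7 arm compared with acetoxy, the second on the fact that only C5–C10 bonding passes through two tertiary cations while the electron-poor acrylate resists protonation, and the third on the thermodynamic preference for the tetrasubstituted alkene under equilibrating acid.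

Step 13
Reactants: 24 methyl (7R,8R,10R)-8β-acetoxyeudesma-4,11(13)-dien-12-oate
Product: 25 methyl (7R,8R,10R)-8β-acetoxy-3-oxoeudesma-4,11(13)-dien-12-oate
Conditions: CrO3, 3,5-dimethylpyrazole (15 equiv each), CH2Cl2, −20 °C
Reagents that add atoms: chromium trioxide, O=[Cr](=O)=O
Why: Allylic oxidation with the hexavalent chromium–3,5-dimethylpyrazole complex should convert the C3 methylene into the conjugated ketone, because the pseudo-axial H3α lies on the open α face whereas the axial H6β is buried under the syn-axial C14 methyl and 8β-acetoxy groups and C6 is inductively deactivated by the neighbouring acrylate and acetate; the electron-poor acrylate is inert.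

Step 14
Reactants: 25 methyl (7R,8R,10R)-8β-acetoxy-3-oxoeudesma-4,11(13)-dien-12-oate
Product: 26 methyl (3S,7R,8R,10R)-8β-acetoxy-3β-hydroxyeudesma-4,11(13)-dien-12-oate
Conditions: NaBH4 (1.0 equiv), CeCl3·7H2O, MeOH, −78 °C
Reagents that add atoms: none
Why: Luche reduction gives 1,2-addition with hydride entering axially from the α face, opposite the angular C14 methyl, to set the pseudo-equatorial 3β-hydroxyl (3S) as in the reduction of steroidal 4-en-3-ones, and low temperature with one equivalent of hydride spares the acrylate from conjugate reduction.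

Step 15
Reactants: 26 methyl (3S,7R,8R,10R)-8β-acetoxy-3β-hydroxyeudesma-4,11(13)-dien-12-oate; 27 (E)-3-methylpent-2-enoic acid
Product: 28 methyl (3S,7R,8R,10R)-8β-acetoxy-3β-[(E)-3-methylpent-2-enoyloxy]eudesma-4,11(13)-dien-12-oate (CNP0118541.1)
Conditions: DCC, DMAP (0.2 equiv), CH2Cl2, 0 °C → rt
Reagents that add atoms: none
Why: Steglich esterification (carbodiimide activation, acyl transfer by DMAP) acylates the allylic alcohol with retention at C3 and, in the absence of strong base, should leave the (E) geometry of the β,β-disubstituted enoate unchanged.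

Compound list
1 | tert-butyl(but-3-yn-1-yloxy)dimethylsilane | C#CCCO[Si](C)(C)C(C)(C)C | starting material
2 | (E)-[4-(tert-butyldimethylsilyloxy)-2-methylbut-1-en-1-yl]dimethylaluminium | C[Al](C)/C=C(\C)CCO[Si](C)(C)C(C)(C)C | intermediate
3 | (E)-tert-butyl[(4-iodo-3-methylbut-3-en-1-yl)oxy]dimethylsilane | I/C=C(\C)CCO[Si](C)(C)C(C)(C)C | intermediate
4 | (4-bromobut-1-yn-1-yl)trimethylsilane | C[Si](C)(C)C#CCCBr | starting material
5 | [4-(trimethylsilyl)but-3-yn-1-yl]zinc bromide | C[Si](C)(C)C#CCC[Zn]Br | intermediate
6 | (E)-tert-butyldimethyl{[3-methyl-8-(trimethylsilyl)oct-3-en-7-yn-1-yl]oxy}silane | C[Si](C)(C)C#CCC/C=C(\C)CCO[Si](C)(C)C(C)(C)C | intermediate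
7 | (E)-tert-butyldimethyl[(3-methyloct-3-en-7-yn-1-yl)oxy]silane | C#CCC/C=C(\C)CCO[Si](C)(C)C(C)(C)C | intermediate
8 | ethylene oxide | C1CO1 | starting material
9 | [(1E,5E)-8-(tert-butyldimethylsilyloxy)-2,6-dimethylocta-1,5-dien-1-yl]dimethylaluminium | C[Al](C)/C=C(\C)CC/C=C(\C)CCO[Si](C)(C)C(C)(C)C | intermediate
10 | lithium butyl[(1E,5E)-8-(tert-butyldimethylsilyloxy)-2,6-dimethylocta-1,5-dien-1-yl]dimethylaluminate | [Li+].CCCC[Al-](C)(C)/C=C(\C)CC/C=C(\C)CCO[Si](C)(C)C(C)(C)C | intermediate
11 | (3E,7E)-10-(tert-butyldimethylsilyloxy)-4,8-dimethyldeca-3,7-dien-1-ol | OCC/C=C(\C)CC/C=C(\C)CCO[Si](C)(C)C(C)(C)C | intermediate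
12 | (3E,7E)-10-(tert-butyldimethylsilyloxy)-4,8-dimethyldeca-3,7-dienal | O=CC/C=C(\C)CC/C=C(\C)CCO[Si](C)(C)C(C)(C)C | intermediate
13 | methyl propiolate | C#CC(=O)OC | starting material
14 | [1-(methoxycarbonyl)ethenyl]diisobutylaluminium | C=C(C(=O)OC)[Al](CC(C)C)CC(C)C | intermediate
15 | methyl (5E,9E)-12-(tert-butyldimethylsilyloxy)-3-hydroxy-6,10-dimethyl-2-methylidenedodeca-5,9-dienoate (racemic at C3) | C=C(C(=O)OC)C(O)C/C=C(\C)CC/C=C(\C)CCO[Si](C)(C)C(C)(C)C | intermediate
16 | methyl (2Z,5E,9E)-2-(bromomethyl)-12-(tert-butyldimethylsilyloxy)-6,10-dimethyldodeca-2,5,9-trienoate | COC(=O)/C(CBr)=C/C/C=C(\C)CC/C=C(\C)CCO[Si](C)(C)C(C)(C)C | intermediate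
17 | methyl (2Z,5E,9E)-2-(bromomethyl)-12-hydroxy-6,10-dimethyldodeca-2,5,9-trienoate | COC(=O)/C(CBr)=C/C/C=C(\C)CC/C=C(\C)CCO | intermediate
18 | methyl (2Z,5E,9E)-2-(bromomethyl)-6,10-dimethyl-12-oxododeca-2,5,9-trienoate | COC(=O)/C(CBr)=C/C/C=C(\C)CC/C=C(\C)CC=O | intermediate
19 | methyl (7R,8R)-8β-(trimethylsilyloxy)germacra-1(10)E,4E,11(13)-trien-12-oate | C=C(C(=O)OC)[C@H]1C/C=C(C)/CC/C=C(C)/C[C@H]1O[Si](C)(C)C | intermediate
20 | methyl (7R,8R)-8β-hydroxygermacra-1(10)E,4E,11(13)-trien-12-oate | C=C(C(=O)OC)[C@H]1C/C=C(C)/CC/C=C(C)/C[C@H]1O | intermediate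
21 | methyl (7R,8R)-8β-acetoxygermacra-1(10)E,4E,11(13)-trien-12-oate | C=C(C(=O)OC)[C@H]1C/C=C(C)/CC/C=C(C)/C[C@H]1OC(C)=O | intermediate
22 | methyl 8β-acetoxy-5αH-eudesma-3,11(13)-dien-12-oate | C=C(C(=O)OC)[C@H]1C[C@H]2C(C)=CCC[C@]2(C)C[C@H]1OC(C)=O | intermediate
23 | methyl 8β-acetoxy-5αH-eudesma-4(15),11(13)-dien-12-oate | C=C(C(=O)OC)[C@H]1C[C@H]2C(=C)CCC[C@]2(C)C[C@H]1OC(C)=O | intermediate
24 | methyl (7R,8R,10R)-8β-acetoxyeudesma-4,11(13)-dien-12-oate | C=C(C(=O)OC)[C@H]1CC2=C(C)CCC[C@]2(C)C[C@H]1OC(C)=O | intermediate
25 | methyl (7R,8R,10R)-8β-acetoxy-3-oxoeudesma-4,11(13)-dien-12-oate | C=C(C(=O)OC)[C@H]1CC2=C(C)C(=O)CC[C@]2(C)C[C@H]1OC(C)=O | intermediate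
26 | methyl (3S,7R,8R,10R)-8β-acetoxy-3β-hydroxyeudesma-4,11(13)-dien-12-oate | C=C(C(=O)OC)[C@H]1CC2=C(C)[C@@H](O)CC[C@]2(C)C[C@H]1OC(C)=O | intermediate
27 | (E)-3-methylpent-2-enoic acid | CC/C(C)=C/C(=O)O | starting material
28 | methyl (3S,7R,8R,10R)-8β-acetoxy-3β-[(E)-3-methylpent-2-enoyloxy]eudesma-4,11(13)-dien-12-oate (CNP0118541.1) | C=C(C(=O)OC)[C@H]1CC2=C(C)[C@@H](OC(=O)/C=C(\C)CC)CC[C@]2(C)C[C@H]1OC(C)=O | target

Total step count: 15. Longest linear sequence: 15 steps (1 → 28); 4, 8, 13 and 27 enter as purchased building blocks.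

Steps most likely to fail

Step 12. The cis arrangement at C7/C8 forces one substituent pseudo-axial in either chair–chair conformer. Closure through the ring-inverted conformer (C7 arm pseudo-axial, 8β-acetoxy pseudo-equatorial) would place the C10 methyl α, and the two conformers may lie close in energy. The axial acetoxy carbonyl may also intercept the C10 cation, and the alkene isomers may not converge fully on C4=C5. The fallback removes the ambiguity by making both ring substituents pseudo-equatorial during ring formation. It sets out from 20. A Mitsunobu reaction with formic acid (PPh3, diisopropyl azodicarboxylate, THF) inverts C8 to methyl (7R,8S)-8α-(formyloxy)germacra-1(10)E,4E,11(13)-trien-12-oate F1. TsOH as in step 12 closes F1 to methyl 8α-(formyloxy)eudesma-4,11(13)-dien-12-oate F2. Mild methanolysis (KHCO3, MeOH) gives methyl 8α-hydroxyeudesma-4,11(13)-dien-12-oate F3. Dess–Martin oxidation gives methyl 8-oxoeudesma-4,11(13)-dien-12-oate F4, which is carried on at once because C7–H is now activated. Reduction at −78 °C (NaBH4, CeCl3·7H2O) from the equatorial α side, away from the syn-axial C14 methyl, gives methyl 8β-hydroxyeudesma-4,11(13)-dien-12-oate F5. Acetylation as in step 11 comes back to the route at 24.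

Step 10. Intermolecular allylation may outrun ring closure (oligomers), the ring may close through a non-chair transition state to the 7,8-trans isomer, and the ligand may discriminate the aldehyde faces poorly in a macrocyclic transition state. The fallback separates ring formation from absolute control. It sets out from 18, which is closed without ligand by stoichiometric CrCl2 (THF, high dilution) to the racemic 7,8-cis hydroxy ester, that is 20 together with its enantiomer methyl (7S,8S)-8-hydroxygermacra-1(10)E,4E,11(13)-trien-12-oate F6. Lipase-catalysed transesterification with vinyl acetate (immobilised Candida antarctica lipase B or Burkholderia cepacia lipase, t-BuOMe, 30 °C) should, by the usual lipase preference for the (R)-carbinol, acetylate only the (8R) enantiomer. F6 is left behind and removed by chromatography, and the fallback comes back to the route at 21.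

Step 13. Hydrogen abstraction at C6 or C15 may compete with C3, or the oxidation may stall or over-oxidise. The fallback replaces direct ketonisation by an ene/[2,3]-sigmatropic hydroxylation whose regiochemistry is set by different factors. It sets out from 24. SeO2 (catalytic) with t-BuOOH in CH2Cl2 must use the open α face, on which H3α is the only axial ring hydrogen, and should give methyl 8β-acetoxy-3α-hydroxyeudesma-4,11(13)-dien-12-oate F7. Dess–Martin oxidation of F7 comes back to the route at 25.

Further compounds
F1 | step 12 | methyl (7R,8S)-8α-(formyloxy)germacra-1(10)E,4E,11(13)-trien-12-oate | C=C(C(=O)OC)[C@H]1C/C=C(C)/CC/C=C(C)/C[C@@H]1OC=O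
F2 | step 12 | methyl 8α-(formyloxy)eudesma-4,11(13)-dien-12-oate | C=C(C(=O)OC)[C@H]1CC2=C(C)CCC[C@]2(C)C[C@@H]1OC=O
F3 | step 12 | methyl 8α-hydroxyeudesma-4,11(13)-dien-12-oate | C=C(C(=O)OC)[C@H]1CC2=C(C)CCC[C@]2(C)C[C@@H]1O
F4 | step 12 | methyl 8-oxoeudesma-4,11(13)-dien-12-oate | C=C(C(=O)OC)[C@H]1CC2=C(C)CCC[C@]2(C)CC1=O
F5 | step 12 | methyl 8β-hydroxyeudesma-4,11(13)-dien-12-oate | C=C(C(=O)OC)[C@H]1CC2=C(C)CCC[C@]2(C)C[C@H]1O
F6 | step 10 | methyl (7S,8S)-8-hydroxygermacra-1(10)E,4E,11(13)-trien-12-oate (enantiomer of 20) | C=C(C(=O)OC)[C@@H]1C/C=C(C)/CC/C=C(C)/C[C@@H]1O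
F7 | step 13 | methyl 8β-acetoxy-3α-hydroxyeudesma-4,11(13)-dien-12-oate | C=C(C(=O)OC)[C@H]1CC2=C(C)[C@H](O)CC[C@]2(C)C[C@H]1OC(C)=O
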